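**Retrosynthetic overview**
1. 8 ⇐ 7: the last step only exchanges two C–Br bonds for C–H; bromine sits at C3' of each ring A (between the two hydroxyls) as a blocking group.
2. 7 ⇐ 5: the biaryl bond is not disconnected as C–C. It is traced back to a C–O bond, the quinol aryl ether 5 (O4' of ring A of one half on the dearomatised para carbon of ring B of the other), which relays to the C3–C5' bond by a [3,3] shift.
3. 5 ⇐ 3 + 3: oxidative dearomative O-arylation with trivalent iodine through the mixed diaryloxyiodane 4; both halves are the same monomer.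
4. 3 ⇐ 1 + 2: Friedel–Crafts acylation of 2-bromoresorcinol with phloretic acid.
5. No ring is formed at any stage; all four benzene rings are bought (two from 1, two from 2). Order of events: ketone C–C, then C–O bond and [3,3] relay, then C–Br to C–H.

Assumption: the target has no stereocentre and its biaryl axis carries only two ortho substituents (both OH), so it rotates freely; the compound is achiral and there is no enantiomer to select. 2-Bromoresorcinol is taken as a catalogue compound.

Ring A is the dihydroxyphenyl ketone ring (primed locants); ring B is the 4-hydroxyphenyl ring.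

**Route**

Step 1
Reactants: 1 2-bromoresorcinol (2-bromobenzene-1,3-diol); 2 phloretic acid (3-(4-hydroxyphenyl)propanoic acid)
Product: 3 1-(3-bromo-2,4-dihydroxyphenyl)-3-(4-hydroxyphenyl)propan-1-one
Conditions: BF3·OEt2 (neat, 6 equiv), 85 °C, 2 h; then aq. NaOAc, rt
Reagents that add atoms: none
Why: Friedel–Crafts (Nencki-type) acylation of a resorcinol by a free carboxylic acid in BF3·OEt2 goes to C4 of 1, the only carbon ortho/para to both hydroxyls that bromine does not occupy, while the monophenolic ring of 2 is far less nucleophilic; no stereocentre is formed.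

Step 2
Reactants: 3 1-(3-bromo-2,4-dihydroxyphenyl)-3-(4-hydroxyphenyl)propan-1-one (two molecules)
Product: 7 1-(3-bromo-2,4-dihydroxyphenyl)-3-{3'-bromo-2',4',6-trihydroxy-5'-[3-(4-hydroxyphenyl)propanoyl]biphenyl-3-yl}propan-1-one, via mixed diaryloxy(phenyl)-λ3-iodane 4 (not isolated), via quinol aryl ether 5 (not isolated), via bis-dienone 6 (not isolated)
Conditions: iodosylbenzene PhIO (0.40 equiv), 4 Å MS, MeCN, −20 °C to rt, 2 h; then 50 °C, 3 h; unreacted 3 recovered
Reagents that add atoms: none
Why: Proposed new method: iodosylbenzene, which brings no carboxylate ligand of its own, is taken up by two molecules of 3 as the mixed iodane 4, in which the acidic 4'-OH of ring A (para to the ketone, ortho to Br, pKa about 7) is the anionic ligand and the electron-rich 4-alkylphenol ring B of the second molecule is the ligand that is oxidised; loss of PhI gives a phenoxenium/aryloxide pair that closes at the alkyl-bearing para carbon of ring B to form the C–O bond of quinol aryl ether 5, whose weak, doubly allylic C–O bond then breaks in an aromatic Claisen-type [3,3] shift that joins C5' of ring A (the only free ortho carbon, C3' being blocked by Br) to the carbon next to the dienone carbonyl and gives bis-dienone 6, and double enolisation of 6 (its two sp3 centres vanish) gives biaryl 7 with a hydroxyl ortho to the new bond on each ring; the closest known reaction types are the trivalent-iodine dearomatisation of 4-alkylphenols by oxygen nucleophiles (para-quinol ethers, spirolactones), the arylation of naphthols by quinone monoacetals through a mixed acetal and [3,3] shift, and the aromatic Claisen rearrangement.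

Step 3
Reactants: 7 1-(3-bromo-2,4-dihydroxyphenyl)-3-{3'-bromo-2',4',6-trihydroxy-5'-[3-(4-hydroxyphenyl)propanoyl]biphenyl-3-yl}propan-1-one
Product: 8 1-(2,4-dihydroxyphenyl)-3-{2',4',6-trihydroxy-5'-[3-(4-hydroxyphenyl)propanoyl]biphenyl-3-yl}propan-1-one (target)
Conditions: H2 (1 atm), 10% Pd/C, NaOAc (2.5 equiv), MeOH, rt
Reagents that add atoms: none
Why: Catalytic hydrodehalogenation of the two aryl C–Br bonds over Pd/C is much faster than reduction of the chelated, electron-rich 2-hydroxyaryl ketones, and NaOAc takes up the HBr; no stereocentre is involved.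

**Compound list**
1 | 2-bromoresorcinol (2-bromobenzene-1,3-diol) | Oc1cccc(O)c1Br | starting material
2 | phloretic acid (3-(4-hydroxyphenyl)propanoic acid) | O=C(O)CCc1ccc(O)cc1 | starting material
3 | 1-(3-bromo-2,4-dihydroxyphenyl)-3-(4-hydroxyphenyl)propan-1-one | O=C(CCc1ccc(O)cc1)c1ccc(O)c(Br)c1O | intermediate
4 | {2-bromo-3-hydroxy-4-[3-(4-hydroxyphenyl)propanoyl]phenoxy}{4-[3-(3-bromo-2,4-dihydroxyphenyl)-3-oxopropyl]phenoxy}(phenyl)-λ3-iodane | O=C(CCc1ccc(O)cc1)c1ccc(OI(c2ccccc2)Oc2ccc(CCC(=O)c3ccc(O)c(Br)c3O)cc2)c(Br)c1O | intermediate (not isolated)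
5 | 4-{2-bromo-3-hydroxy-4-[3-(4-hydroxyphenyl)propanoyl]phenoxy}-4-[3-(3-bromo-2,4-dihydroxyphenyl)-3-oxopropyl]cyclohexa-2,5-dien-1-one | O=C1C=CC(CCC(=O)c2ccc(O)c(Br)c2O)(Oc2ccc(C(=O)CCc3ccc(O)cc3)c(O)c2Br)C=C1 | intermediate (not isolated)
6 | 6-{3-bromo-4-hydroxy-2-oxo-5-[3-(4-hydroxyphenyl)propanoyl]cyclohexa-3,5-dien-1-yl}-4-[3-(3-bromo-2,4-dihydroxyphenyl)-3-oxopropyl]cyclohexa-2,4-dien-1-one (diastereomer mixture; both sp3 centres are lost on enolisation) | O=C1C=CC(CCC(=O)c2ccc(O)c(Br)c2O)=CC1C1C=C(C(=O)CCc2ccc(O)cc2)C(O)=C(Br)C1=O | intermediate (not isolated)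
7 | 1-(3-bromo-2,4-dihydroxyphenyl)-3-{3'-bromo-2',4',6-trihydroxy-5'-[3-(4-hydroxyphenyl)propanoyl]biphenyl-3-yl}propan-1-one | O=C(CCc1ccc(O)c(-c2cc(C(=O)CCc3ccc(O)cc3)c(O)c(Br)c2O)c1)c1ccc(O)c(Br)c1O | intermediate
8 | 1-(2,4-dihydroxyphenyl)-3-{2',4',6-trihydroxy-5'-[3-(4-hydroxyphenyl)propanoyl]biphenyl-3-yl}propan-1-one (achiral) | O=C(CCc1ccc(O)c(-c2cc(C(=O)CCc3ccc(O)cc3)c(O)cc2O)c1)c1ccc(O)cc1O | target

**Step count and risks**
Total steps: 3. Longest linear sequence: 3 (1 + 2 → 3 → 7 → 8).

The three steps most likely to fail, in order of risk: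

Step 2 (the proposed new step). Possible failures:
- the ion pair closes at an ortho carbon of ring B and gives a diaryl ether;
- two ring B oxygens pair up and give the ring B–ring B biphenol;
- the shift attacks the bromine-bearing C3';
- the product, which still holds a free ring B, is oxidised further; this is why only 0.40 equiv of oxidant is used and 3 is recovered.

The fallback uses known chemistry only. It makes the biaryl bond by Suzuki–Miyaura coupling of two halves that already carry every hydroxyl and need no blocking bromine. It sets out from 2 and comes back to the route at 8, so step 3 is bypassed as well. Friedel–Crafts acylation of 4-bromoresorcinol with 2 (BF3·OEt2, 85 °C) gives 1-(5-bromo-2,4-dihydroxyphenyl)-3-(4-hydroxyphenyl)propan-1-one F1. Separately, 2 is brominated ortho to its hydroxyl (NBS, MeCN, 0 °C) to 3-(3-bromo-4-hydroxyphenyl)propanoic acid F2, which acylates resorcinol (BF3·OEt2, 85 °C) to 3-(3-bromo-4-hydroxyphenyl)-1-(2,4-dihydroxyphenyl)propan-1-one F3. Miyaura borylation of F3 (B2pin2, Pd(dppf)Cl2, KOAc, dioxane, 90 °C) gives 1-(2,4-dihydroxyphenyl)-3-[4-hydroxy-3-(4,4,5,5-tetramethyl-1,3,2-dioxaborolan-2-yl)phenyl]propan-1-one F4. Coupling of F4 with F1 (Pd(OAc)2, SPhos, K3PO4, dioxane/H2O, 80 °C) gives 8.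

Step 1. Risk: acid-promoted migration or loss of the bromine at 85 °C, or incomplete release of the product from boron on work-up. The fallback is a Houben–Hoesch acylation at low temperature; it sets out from 1 and comes back at 3. Compound 1 and 3-(4-hydroxyphenyl)propanenitrile with ZnCl2 and dry HCl in Et2O at 0 °C give 1-(3-bromo-2,4-dihydroxyphenyl)-3-(4-hydroxyphenyl)propan-1-iminium chloride F5, which is hydrolysed in water at 100 °C to 3.

Step 3. Risk: slow hydrogenolysis of a bromine flanked by two hydroxyls, or partial reduction of the aryl ketones on long exposure. The fallback replaces surface hydrogenolysis by a radical-chain hydrodebromination; it sets out from 7 and comes back at 8. Bu3SnH (3 equiv) and AIBN in THF at 70 °C remove both bromines; stannyl radicals do not touch the carbonyl groups, and any phenoxyl radical is reduced back by the tin hydride. No new compound is made on the way.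

**Further compounds**
F1 | step 2 | 1-(5-bromo-2,4-dihydroxyphenyl)-3-(4-hydroxyphenyl)propan-1-one | O=C(CCc1ccc(O)cc1)c1cc(Br)c(O)cc1O
F2 | step 2 | 3-(3-bromo-4-hydroxyphenyl)propanoic acid | O=C(O)CCc1ccc(O)c(Br)c1
F3 | step 2 | 3-(3-bromo-4-hydroxyphenyl)-1-(2,4-dihydroxyphenyl)propan-1-one | O=C(CCc1ccc(O)c(Br)c1)c1ccc(O)cc1O
F4 | step 2 | 1-(2,4-dihydroxyphenyl)-3-[4-hydroxy-3-(4,4,5,5-tetramethyl-1,3,2-dioxaborolan-2-yl)phenyl]propan-1-one | O=C(CCc1ccc(O)c(B2OC(C)(C)C(C)(C)O2)c1)c1ccc(O)cc1O
F5 | step 1 | 1-(3-bromo-2,4-dihydroxyphenyl)-3-(4-hydroxyphenyl)propan-1-iminium chloride | [NH2+]=C(CCc1ccc(O)cc1)c1ccc(O)c(Br)c1O.[Cl-]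
F0 | step 3 | none | none
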